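**Assumption:** the target has no stereocentre and no stable stereoaxis (the SMILES carries no stereo descriptors), so it is achiral and "single enantiomer" does not apply.

## Retrosynthetic overview
1. The C–Br next to the ether oxygen on the methoxy ring comes from an aryl amine by Sandmeyer bromination.
2. The other two bromines of that ring come from electrophilic bromination of the aniline, where NH2 and OMe direct to the same two carbons.
3. The amine comes from a nitro group, which first serves to activate an ortho C–F bond.
4. The diaryl ether comes from SNAr of 2-bromophenol on 2-fluoro-3-nitroanisole.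
5. No ring is formed; both benzene rings are bought.

## Route

Step 1
Reactants: 1 2-fluoro-3-nitroanisole (2-fluoro-1-methoxy-3-nitrobenzene); 2 2-bromophenol
Product: 3 1-bromo-2-(2-methoxy-6-nitrophenoxy)benzene
Conditions: K2CO3 (2 equiv), DMF, 90 °C
Reagents that add atoms: none
Why: Nucleophilic aromatic substitution (SNAr, Meisenheimer pathway) in which the ortho-nitro group activates the C–F bond for attack by the phenoxide, while the OMe (meta to NO2) and the aryl bromide are inert.

Step 2
Reactants: 3 1-bromo-2-(2-methoxy-6-nitrophenoxy)benzene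
Product: 4 2-(2-bromophenoxy)-3-methoxyaniline
Conditions: Fe powder (5 equiv), AcOH, EtOH/H2O, 70 °C
Reagents that add atoms: none
Why: Béchamp-type dissolving-metal nitro reduction, which takes NO2 to NH2 by electron transfer and, unlike Pd/H2, leaves the aryl C–Br and the ether untouched.

Step 3
Reactants: 4 2-(2-bromophenoxy)-3-methoxyaniline
Product: 5 4,6-dibromo-2-(2-bromophenoxy)-3-methoxyaniline
Conditions: NBS (2.05 equiv), MeCN, 0 °C to rt
Reagents that add atoms: N-bromosuccinimide (NBS), O=C1CCC(=O)N1Br
Why: Electrophilic aromatic bromination in which NH2 and OMe both direct to C4 and C6 (each is ortho/para to both donors), C5 is meta to both, C2 is blocked, and the bromophenoxy ring is far less nucleophilic, so two equivalents stop at the dibromide.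

Step 4
Reactants: 5 4,6-dibromo-2-(2-bromophenoxy)-3-methoxyaniline
Product: 7 1,2,5-tribromo-3-(2-bromophenoxy)-4-methoxybenzene, via arenediazonium bromide 6 (not isolated)
Conditions: t-BuONO (1.5 equiv), CuBr2 (1.2 equiv), MeCN, 0 to 60 °C
Reagents that add atoms: copper(II) bromide, Br[Cu]Br (the new Br of 7); tert-butyl nitrite, CC(C)(C)ON=O (its N is held only in intermediate 6 and leaves as N2)
Why: Sandmeyer bromination under anhydrous Doyle conditions, which diazotises the weakly basic, hindered aniline and lets stoichiometric CuBr2 trap the aryl radical by bromine transfer faster than it can cyclise onto the neighbouring ring (Pschorr).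

## Compound list
1 | 2-fluoro-3-nitroanisole (2-fluoro-1-methoxy-3-nitrobenzene) | COc1cccc([N+](=O)[O-])c1F | starting material
2 | 2-bromophenol | Oc1ccccc1Br | starting material
3 | 1-bromo-2-(2-methoxy-6-nitrophenoxy)benzene | COc1cccc([N+](=O)[O-])c1Oc1ccccc1Br | intermediate
4 | 2-(2-bromophenoxy)-3-methoxyaniline | COc1cccc(N)c1Oc1ccccc1Br | intermediate
5 | 4,6-dibromo-2-(2-bromophenoxy)-3-methoxyaniline | COc1c(Br)cc(Br)c(N)c1Oc1ccccc1Br | intermediate
6 | 4,6-dibromo-2-(2-bromophenoxy)-3-methoxybenzenediazonium bromide | COc1c(Br)cc(Br)c([N+]#N)c1Oc1ccccc1Br.[Br-] | intermediate (not isolated)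
7 | 1,2,5-tribromo-3-(2-bromophenoxy)-4-methoxybenzene (= 3,4,6-tribromo-2-(2-bromophenoxy)anisole) | COc1c(Br)cc(Br)c(Br)c1Oc1ccccc1Br | target

## Summary
Total step count: 4. Longest linear sequence: 4 steps (1 → 3 → 4 → 5 → 7).

Steps most likely to fail, with fallbacks:

**Step 4 (Sandmeyer on a 2,6-disubstituted, weakly basic aniline).** The risks are incomplete diazotisation, hydrodediazoniation, and radical cyclisation to a dibenzofuran. The fallback sets out from 5 and comes back at 7. Compound 5 is diazotised with t-BuONO/BF3·OEt2 in THF at −15 °C to give 4,6-dibromo-2-(2-bromophenoxy)-3-methoxybenzenediazonium tetrafluoroborate F1. This is quenched cold with Et2NH/K2CO3 to the isolable, chromatographable masked diazonium 1-[4,6-dibromo-2-(2-bromophenoxy)-3-methoxyphenyl]-3,3-diethyltriaz-1-ene F2. Heating the purified triazene with TMSBr in MeCN at 60 °C releases the aryl bromide 7 without copper, in the presence of a large excess of bromide.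

**Step 1 (SNAr at a fluoride flanked by OMe and NO2 with an ortho-substituted phenoxide).** The risk is sluggish or incomplete substitution. The fallback reverses the polarity of the ether coupling; it sets out from 1 and comes back at 3. Compound 1 is hydrolysed with the small nucleophile hydroxide (KOH, DMSO/H2O, 80 °C, then HCl) to 2-methoxy-6-nitrophenol F3, which can also be bought. In a separate flask, 1-bromo-2-iodobenzene is oxidised with mCPBA/TsOH·H2O in MeCN to 1-bromo-2-[hydroxy(tosyloxy)-λ3-iodanyl]benzene F4, which is not isolated. Adding 1,3,5-trimethoxybenzene converts it to (2-bromophenyl)(2,4,6-trimethoxyphenyl)iodonium tosylate F5. The phenoxide of F3 (K2CO3, MeCN, 60 °C) then takes the 2-bromophenyl group from F5 by metal-free ligand coupling, with the electron-rich trimethoxyphenyl group acting as the non-transferred ligand, to give 3.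

**Step 3 (double bromination of a free aniline).** The risks are oxidation of the electron-rich aniline, mono/di mixtures, and traces of bromination para to oxygen on the other ring. The fallback is a protecting-group detour; it sets out from 4 and comes back at 5. Compound 4 is converted with Boc2O in THF at reflux to tert-butyl N-[2-(2-bromophenoxy)-3-methoxyphenyl]carbamate F6. The carbamate is no longer oxidisable, and OMe and NHBoc still direct to the same two carbons. NBS (2.1 equiv) in DMF at rt gives tert-butyl N-[4,6-dibromo-2-(2-bromophenoxy)-3-methoxyphenyl]carbamate F7. TFA/CH2Cl2 at rt then returns 5.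

## Further compounds
F1 | step 4 | 4,6-dibromo-2-(2-bromophenoxy)-3-methoxybenzenediazonium tetrafluoroborate | COc1c(Br)cc(Br)c([N+]#N)c1Oc1ccccc1Br.F[B-](F)(F)F
F2 | step 4 | 1-[4,6-dibromo-2-(2-bromophenoxy)-3-methoxyphenyl]-3,3-diethyltriaz-1-ene | CCN(CC)/N=N/c1c(Br)cc(Br)c(OC)c1Oc1ccccc1Br
F3 | step 1 | 2-methoxy-6-nitrophenol | COc1cccc([N+](=O)[O-])c1O
F4 | step 1 | 1-bromo-2-[hydroxy(tosyloxy)-λ3-iodanyl]benzene | Cc1ccc(S(=O)(=O)OI(O)c2ccccc2Br)cc1
F5 | step 1 | (2-bromophenyl)(2,4,6-trimethoxyphenyl)iodonium 4-methylbenzenesulfonate | COc1cc(OC)c([I+]c2ccccc2Br)c(OC)c1.Cc1ccc(S(=O)(=O)[O-])cc1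
F6 | step 3 | tert-butyl N-[2-(2-bromophenoxy)-3-methoxyphenyl]carbamate | COc1cccc(NC(=O)OC(C)(C)C)c1Oc1ccccc1Br
F7 | step 3 | tert-butyl N-[4,6-dibromo-2-(2-bromophenoxy)-3-methoxyphenyl]carbamate | COc1c(Br)cc(Br)c(NC(=O)OC(C)(C)C)c1Oc1ccccc1Br
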